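**Retrosynthetic overview**

1. The target is a 2,5-diaryl-3,4-bis(hydroxymethyl)tetrahydrofuran (ring O1–C2–C3–C4–C5, C5 being the first stereocentre of the SMILES) with 2,3-trans, 3,4-trans and 4,5-cis substituents. The plan rests on the cis pair C4(CH2OH)/C5(aryl) next to the one-carbon branch on C3, which is the pattern of a cis-β,γ-disubstituted α-methylene-γ-butyrolactone (C2 as carbonyl, C3 as exocyclic methylene).
2. Late disconnections: the C2–aryl bond (Friedel–Crafts arylation of a lactol acetate with 2,6-dimethoxyphenol, trans to C3) and the O–CH2 bond of the C3 branch (oxa-Michael addition of benzyl alcohol).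
3. Key disconnection: C4–C5 and O1–C2, by allylboration of O-tosyl syringaldehyde with a 2-(methoxycarbonyl)allyl pinacol boronate carrying CH2OBn cis to CH2B under a chiral phosphoric acid, then lactonisation.
4. The boronate comes from methyl acrylate and benzyloxyacetaldehyde (Baylis–Hillman reaction, acetate, SN2′ borylation).
5. Ring order: the five-membered oxygen ring is the only ring made; it is closed once, as the lactone in the key step, and kept to the end.

Key step: step 5

Remark: the ring numbering O1, C2, C3, C4, C5 of the target is used for every ring compound (C2 = lactone carbonyl or lactol carbon, C5 = carbon from the aldehyde); Ts = 4-methylbenzenesulfonyl, Bpin = 4,4,5,5-tetramethyl-1,3,2-dioxaborolan-2-yl.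

**Route**

Step 1
Reactants: 1 syringaldehyde
Product: 2 4-formyl-2,6-dimethoxyphenyl 4-methylbenzenesulfonate
Conditions: TsCl, Et3N, DMAP (cat.), CH2Cl2, 0 °C → rt
Reagents that add atoms: 4-methylbenzenesulfonyl chloride, Cc1ccc(cc1)S(=O)(=O)Cl
Why: Routine O-sulfonylation of a phenol, the tosylate being chosen because it makes the aldehyde more electrophilic and takes the para oxygen lone pair out of conjugation with the later benzylic C5.

Step 2
Reactants: 3 methyl acrylate; 4 benzyloxyacetaldehyde
Product: 5 methyl 4-(benzyloxy)-3-hydroxy-2-methylidenebutanoate (racemic)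
Conditions: DABCO (0.3 equiv), MeOH, rt
Reagents that add atoms: none
Why: Morita–Baylis–Hillman reaction, for which α-alkoxy aldehydes are reactive partners, and the racemic carbinol centre is erased in step 4.

Step 3
Reactants: 5 methyl 4-(benzyloxy)-3-hydroxy-2-methylidenebutanoate
Product: 6 methyl 3-acetoxy-4-(benzyloxy)-2-methylidenebutanoate (racemic)
Conditions: Ac2O, pyridine, DMAP (cat.), CH2Cl2, 0 °C
Reagents that add atoms: acetic anhydride, CC(=O)OC(C)=O
Why: Standard acylation of a secondary allylic alcohol installs the leaving group for the SN2′ step, a short cold reaction avoiding allylic transposition of the acetate.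

Step 4
Reactants: 6 methyl 3-acetoxy-4-(benzyloxy)-2-methylidenebutanoate; 7 bis(pinacolato)diboron
Product: 8 methyl (E)-4-(benzyloxy)-2-[(4,4,5,5-tetramethyl-1,3,2-dioxaborolan-2-yl)methyl]but-2-enoate (CH2OBn cis to CH2B)
Conditions: CuCl (10 mol%), LiCl, KOAc, DMF, rt
Reagents that add atoms: none
Why: CuCl-catalysed SN2′ borylation of a Baylis–Hillman acetate: a Cu–Bpin species adds to the acrylate terminus, acetate is expelled, and ester-derived acetates are expected to give the trisubstituted alkene with the γ-substituent trans to the ester, here CH2OBn cis to CH2B (E by the sequence rules), a geometry to be confirmed by NOE because it later defines the 4,5-cis relation.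

Step 5
Reactants: 2 4-formyl-2,6-dimethoxyphenyl 4-methylbenzenesulfonate; 8 methyl (E)-4-(benzyloxy)-2-[(Bpin)methyl]but-2-enoate
Product: 10 (4S,5S)-4-[(benzyloxy)methyl]-5-[3,5-dimethoxy-4-(tosyloxy)phenyl]-3-methylidenedihydrofuran-2(3H)-one (4,5-cis), via syn-homoallylic pinacol borate 9 (not isolated)
Conditions: (S)-TRIP [(S)-3,3′-bis(2,4,6-triisopropylphenyl)-1,1′-binaphthyl-2,2′-diyl hydrogen phosphate] (10 mol%), 4 Å MS, PhMe, 0 °C → rt; then p-TsOH·H2O (10 mol%), rt
Reagents that add atoms: none
Why: Proposed new method: the phosphoric acid is expected to hydrogen-bond through its P–OH to a dioxaborolane oxygen of 8 and through its P=O to the formyl hydrogen of 2, which raises the Lewis acidity of boron and lets the allyl group pass to the aldehyde in a closed chair six-membered transition state (B–O and C4–C5 formed together, double bond shifted to the exocyclic C3 methylene). The closest known reactions are the chiral phosphoric acid-catalysed allyl- and crotylboration of aryl aldehydes with pinacol boronates and the Sc(OTf)3- or TfOH-catalysed allylboration–lactonisation of 2-alkoxycarbonyl allylboronates; the untested element is the combination of the chiral acid with the less nucleophilic ester-bearing boronate. The lactone ring closes by 5-exo-trig acyl substitution of the C5 oxygen of borate 9 on the methyl ester (O1–C2), driven to completion by the p-TsOH added once the aldehyde is consumed. C4 is fixed relative to C5 by the alkene geometry of 8: with the aryl group equatorial in the chair, the CH2OBn group cis to CH2B must sit axial, so the adduct is syn and the lactone 4,5-cis. C5 (S, attack on the Si face of the aldehyde) is fixed by the catalyst, the (S)-acid being chosen by analogy with the Re-face preference of the (R)-acid in the allylboration of benzaldehyde, an assignment to be verified before scale-up. The step needs face selectivity and retention of the cis relation: the ester-deactivated boronate has almost no uncatalysed background reaction at this temperature, and the tosyloxy group para to the benzylic carbon disfavours the benzylic ionisation that scrambles cis lactones of electron-rich aryl aldehydes under acid.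

Step 6
Reactants: 10 (4S,5S)-α-methylene lactone; 11 benzyl alcohol
Product: 12 (3S,4S,5S)-3,4-bis[(benzyloxy)methyl]-5-[3,5-dimethoxy-4-(tosyloxy)phenyl]dihydrofuran-2(3H)-one (3,4-trans, 4,5-cis)
Conditions: BnOH (5 equiv), t-BuOK (10 mol%), THF, 0 °C → rt; AcOH quench
Reagents that add atoms: none
Why: Base-catalysed oxa-Michael addition of benzyl alcohol to the exocyclic enoate of an α-methylene-γ-butyrolactone, run cold with excess alcohol so that addition outruns γ-deprotonation; the addition is reversible and C3 stays epimerisable under the alkoxide, so the product should settle as the more stable isomer with the C3 branch trans to the C4 branch (C3 S).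

Step 7
Reactants: 12 (3S,4S,5S)-lactone
Product: 13 (3S,4S,5S)-3,4-bis[(benzyloxy)methyl]-5-[3,5-dimethoxy-4-(tosyloxy)phenyl]tetrahydrofuran-2-ol (anomer mixture)
Conditions: i-Bu2AlH (1.2 equiv), CH2Cl2, −78 °C; aq. potassium sodium tartrate
Reagents that add atoms: none
Why: Partial reduction of a γ-lactone to the lactol with i-Bu2AlH at −78 °C is standard because over-reduction is slow at this temperature, and the aryl sulfonate, the benzyl ethers and the three stereocentres are left untouched.

Step 8
Reactants: 13 lactol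
Product: 14 (3S,4S,5S)-3,4-bis[(benzyloxy)methyl]-5-[3,5-dimethoxy-4-(tosyloxy)phenyl]tetrahydrofuran-2-yl acetate (anomer mixture)
Conditions: Ac2O, pyridine, DMAP (cat.), CH2Cl2, 0 °C → rt
Reagents that add atoms: acetic anhydride, CC(=O)OC(C)=O
Why: O-acetylation of the anomeric hydroxyl provides a leaving group that ionises cleanly with BF3·OEt2, the anomer mixture being of no consequence because both anomers lead to the same cation.

Step 9
Reactants: 14 lactol acetate; 15 2,6-dimethoxyphenol
Product: 17 (2R,3S,4S,5S)-3,4-bis[(benzyloxy)methyl]-2-(4-hydroxy-3,5-dimethoxyphenyl)-5-[3,5-dimethoxy-4-(tosyloxy)phenyl]tetrahydrofuran (2,3-trans, 3,4-trans, 4,5-cis), via cyclic oxocarbenium ion 16 (not isolated)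
Conditions: BF3·OEt2 (2 equiv), 15 (3 equiv), CH2Cl2, −78 → −30 °C
Reagents that add atoms: none
Why: Lewis acid-promoted Friedel–Crafts C-arylation of oxocarbenium ion 16, as used for C-aryl glycosides and 2-aryl tetrahydrofuran lignans: the phenol reacts at its unhindered position para to OH, approach anti to the adjacent C3 branch gives the 2,3-trans product (C2 R), which is also the more stable C2 epimer, and the electron-poor tosyloxyaryl group keeps the cis C5–O bond from ionising.

Step 10
Reactants: 17 tosylate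
Product: 18 (2R,3S,4S,5S)-3,4-bis[(benzyloxy)methyl]-2,5-bis(4-hydroxy-3,5-dimethoxyphenyl)tetrahydrofuran
Conditions: KOH (5 equiv), EtOH/H2O, 70 °C; then aq. NH4Cl
Reagents that add atoms: none
Why: Alkaline hydrolysis of an aryl sulfonate by hydroxide attack at sulfur frees the phenol without touching the benzyl ethers, the temperature being kept moderate so that the phenoxides do not open the ring through a quinone methide.

Step 11
Reactants: 18 bis-phenol dibenzyl ether
Product: 19 [(2R,3S,4S,5S)-2,5-bis(4-hydroxy-3,5-dimethoxyphenyl)tetrahydrofuran-3,4-diyl]dimethanol (target; 2,3-trans, 3,4-trans, 4,5-cis)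
Conditions: H2 (1 atm), Pd(OH)2/C, EtOAc/MeOH, rt
Reagents that add atoms: none
Why: Hydrogenolysis of the two primary benzyl ethers over Pd(OH)2/C in a neutral solvent at ambient pressure, stopped at full conversion because the benzylic ring C–O bonds are cleaved more slowly under these conditions, and no stereocentre is affected.

**Compound list**

1 | syringaldehyde | COc1cc(C=O)cc(OC)c1O | starting material
2 | 4-formyl-2,6-dimethoxyphenyl 4-methylbenzenesulfonate | COc1cc(C=O)cc(OC)c1OS(=O)(=O)c1ccc(C)cc1 | intermediate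
3 | methyl acrylate | C=CC(=O)OC | starting material
4 | benzyloxyacetaldehyde | O=CCOCc1ccccc1 | starting material
5 | methyl 4-(benzyloxy)-3-hydroxy-2-methylidenebutanoate (racemic) | C=C(C(=O)OC)C(O)COCc1ccccc1 | intermediate
6 | methyl 3-acetoxy-4-(benzyloxy)-2-methylidenebutanoate (racemic) | C=C(C(=O)OC)C(OC(C)=O)COCc1ccccc1 | intermediate
7 | bis(pinacolato)diboron | CC1(C)OB(OC1(C)C)B1OC(C)(C)C(C)(C)O1 | starting material
8 | methyl (E)-4-(benzyloxy)-2-[(4,4,5,5-tetramethyl-1,3,2-dioxaborolan-2-yl)methyl]but-2-enoate | COC(=O)/C(CB1OC(C)(C)C(C)(C)O1)=C/COCc1ccccc1 | intermediate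
9 | methyl (3S,4S)-3-[(benzyloxy)methyl]-4-[3,5-dimethoxy-4-(tosyloxy)phenyl]-2-methylidene-4-[(4,4,5,5-tetramethyl-1,3,2-dioxaborolan-2-yl)oxy]butanoate (syn; not isolated) | COc1cc([C@@H](OB2OC(C)(C)C(C)(C)O2)[C@H](COCc2ccccc2)C(=C)C(=O)OC)cc(OC)c1OS(=O)(=O)c1ccc(C)cc1 | intermediate
10 | (4S,5S)-4-[(benzyloxy)methyl]-5-[3,5-dimethoxy-4-(tosyloxy)phenyl]-3-methylidenedihydrofuran-2(3H)-one | COc1cc([C@H]2OC(=O)C(=C)[C@H]2COCc2ccccc2)cc(OC)c1OS(=O)(=O)c1ccc(C)cc1 | intermediate
11 | benzyl alcohol | OCc1ccccc1 | starting material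
12 | (3S,4S,5S)-3,4-bis[(benzyloxy)methyl]-5-[3,5-dimethoxy-4-(tosyloxy)phenyl]dihydrofuran-2(3H)-one | COc1cc([C@H]2OC(=O)[C@H](COCc3ccccc3)[C@H]2COCc2ccccc2)cc(OC)c1OS(=O)(=O)c1ccc(C)cc1 | intermediate
13 | (3S,4S,5S)-3,4-bis[(benzyloxy)methyl]-5-[3,5-dimethoxy-4-(tosyloxy)phenyl]tetrahydrofuran-2-ol (anomer mixture) | COc1cc([C@H]2OC(O)[C@H](COCc3ccccc3)[C@H]2COCc2ccccc2)cc(OC)c1OS(=O)(=O)c1ccc(C)cc1 | intermediate
14 | (3S,4S,5S)-3,4-bis[(benzyloxy)methyl]-5-[3,5-dimethoxy-4-(tosyloxy)phenyl]tetrahydrofuran-2-yl acetate (anomer mixture) | COc1cc([C@H]2OC(OC(C)=O)[C@H](COCc3ccccc3)[C@H]2COCc2ccccc2)cc(OC)c1OS(=O)(=O)c1ccc(C)cc1 | intermediate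
15 | 2,6-dimethoxyphenol | COc1cccc(OC)c1O | starting material
16 | (3S,4S,5S)-3,4-bis[(benzyloxy)methyl]-5-[3,5-dimethoxy-4-(tosyloxy)phenyl]-4,5-dihydro-3H-furan-1-ium (cyclic oxocarbenium ion; not isolated) | COc1cc([C@H]2[O+]=C[C@H](COCc3ccccc3)[C@H]2COCc2ccccc2)cc(OC)c1OS(=O)(=O)c1ccc(C)cc1 | intermediate
17 | (2R,3S,4S,5S)-3,4-bis[(benzyloxy)methyl]-2-(4-hydroxy-3,5-dimethoxyphenyl)-5-[3,5-dimethoxy-4-(tosyloxy)phenyl]tetrahydrofuran | COc1cc([C@H]2O[C@@H](c3cc(OC)c(O)c(OC)c3)[C@H](COCc3ccccc3)[C@H]2COCc2ccccc2)cc(OC)c1OS(=O)(=O)c1ccc(C)cc1 | intermediate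
18 | (2R,3S,4S,5S)-3,4-bis[(benzyloxy)methyl]-2,5-bis(4-hydroxy-3,5-dimethoxyphenyl)tetrahydrofuran | COc1cc([C@H]2O[C@@H](c3cc(OC)c(O)c(OC)c3)[C@H](COCc3ccccc3)[C@H]2COCc2ccccc2)cc(OC)c1O | intermediate
19 | [(2R,3S,4S,5S)-2,5-bis(4-hydroxy-3,5-dimethoxyphenyl)tetrahydrofuran-3,4-diyl]dimethanol | COc1cc([C@H]2O[C@@H](c3cc(OC)c(O)c(OC)c3)[C@H](CO)[C@H]2CO)cc(OC)c1O | target

**Step count**

Total steps: 11. Longest linear sequence: 10 steps (steps 2–11, from methyl acrylate and benzyloxyacetaldehyde to 19).

**Steps most likely to fail, with fallbacks**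

Step 5. The chiral acid may turn over too slowly on the ester-deactivated, γ-substituted boronate, or the two aldehyde faces may be poorly differentiated. In that case aldehyde 2 and boronate 8 are combined with Sc(OTf)3 (10 mol%) in toluene at room temperature, the established Lewis acid-catalysed allylboration–lactonisation of 2-alkoxycarbonyl allylboronates. This should give the cis lactone as a racemate, that is 10 together with its mirror image (4R,5R)-4-[(benzyloxy)methyl]-5-[3,5-dimethoxy-4-(tosyloxy)phenyl]-3-methylidenedihydrofuran-2(3H)-one F1. The enantiomers are separated by preparative chromatography on a chiral stationary phase, and the route is rejoined at 10.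

Step 9. The arene may attack through the position meta to its hydroxyl, the C2 face may be poorly differentiated, or the acid may reopen the new benzylic ether and lead to a second arylation. The fallback brings the second aryl group in as an organometallic reagent of fixed regiochemistry, setting out from lactol 13. Commercial 4-bromo-2,6-dimethoxyphenol is benzylated (BnBr, K2CO3, DMF) to 2-(benzyloxy)-5-bromo-1,3-dimethoxybenzene F2, which with n-BuLi in THF at −78 °C gives [4-(benzyloxy)-3,5-dimethoxyphenyl]lithium F3. This reagent (2.5 equiv) adds to 13 through its open hydroxy aldehyde form and gives (2S,3S,4S)-1-[4-(benzyloxy)-3,5-dimethoxyphenyl]-2,3-bis[(benzyloxy)methyl]-4-[3,5-dimethoxy-4-(tosyloxy)phenyl]butane-1,4-diol F4 as a mixture of epimers at the new carbinol. Catalytic p-TsOH in CH2Cl2 at 0 °C should ionise only the electron-rich benzylic alcohol, and the hydroxyl on the tosyloxyaryl carbon closes the ring under thermodynamic control, its own C–O bond never being broken. The product is (2R,3S,4S,5S)-2-[4-(benzyloxy)-3,5-dimethoxyphenyl]-3,4-bis[(benzyloxy)methyl]-5-[3,5-dimethoxy-4-(tosyloxy)phenyl]tetrahydrofuran F5. KOH in EtOH/H2O removes the tosyl group to give (2R,3S,4S,5S)-2-[4-(benzyloxy)-3,5-dimethoxyphenyl]-3,4-bis[(benzyloxy)methyl]-5-(4-hydroxy-3,5-dimethoxyphenyl)tetrahydrofuran F6. Hydrogenolysis of the three benzyl ethers (H2, Pd(OH)2/C, EtOAc/MeOH) then leads directly to 19.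

Step 6. The base may move the exocyclic double bond into the ring with loss of the C4 centre, the alkoxide may attack the sulfonate, or C3 may not equilibrate cleanly. The fallback introduces the oxygen of the C3 branch through boron, setting out from 10. Conjugate borylation of 10 with 7 (CuCl 5 mol%, DPEphos, NaOt-Bu cat., MeOH, THF, rt), a known β-borylation of unsaturated esters and lactones under nearly neutral conditions, gives (4S,5S)-4-[(benzyloxy)methyl]-5-[3,5-dimethoxy-4-(tosyloxy)phenyl]-3-[(4,4,5,5-tetramethyl-1,3,2-dioxaborolan-2-yl)methyl]dihydrofuran-2(3H)-one F7 as a C3 epimer mixture. Oxidation of the C–B bond with NaBO3·4H2O in THF/H2O, followed by brief DBU treatment to equilibrate C3, should give (3S,4S,5S)-4-[(benzyloxy)methyl]-5-[3,5-dimethoxy-4-(tosyloxy)phenyl]-3-(hydroxymethyl)dihydrofuran-2(3H)-one F8. Benzyl 2,2,2-trichloroacetimidate with catalytic TfOH in CH2Cl2 then benzylates the primary alcohol without alkoxide, and the route is rejoined at 12.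

**Further compounds**

F1 | step 5 | (4R,5R)-4-[(benzyloxy)methyl]-5-[3,5-dimethoxy-4-(tosyloxy)phenyl]-3-methylidenedihydrofuran-2(3H)-one | COc1cc([C@@H]2OC(=O)C(=C)[C@@H]2COCc2ccccc2)cc(OC)c1OS(=O)(=O)c1ccc(C)cc1
F2 | step 9 | 2-(benzyloxy)-5-bromo-1,3-dimethoxybenzene | COc1cc(Br)cc(OC)c1OCc1ccccc1
F3 | step 9 | [4-(benzyloxy)-3,5-dimethoxyphenyl]lithium | [Li]c1cc(OC)c(OCc2ccccc2)c(OC)c1
F4 | step 9 | (2S,3S,4S)-1-[4-(benzyloxy)-3,5-dimethoxyphenyl]-2,3-bis[(benzyloxy)methyl]-4-[3,5-dimethoxy-4-(tosyloxy)phenyl]butane-1,4-diol (C1 epimer mixture) | COc1cc([C@@H](O)[C@H](COCc2ccccc2)[C@@H](COCc2ccccc2)C(O)c2cc(OC)c(OCc3ccccc3)c(OC)c2)cc(OC)c1OS(=O)(=O)c1ccc(C)cc1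
F5 | step 9 | (2R,3S,4S,5S)-2-[4-(benzyloxy)-3,5-dimethoxyphenyl]-3,4-bis[(benzyloxy)methyl]-5-[3,5-dimethoxy-4-(tosyloxy)phenyl]tetrahydrofuran | COc1cc([C@H]2O[C@@H](c3cc(OC)c(OCc4ccccc4)c(OC)c3)[C@H](COCc3ccccc3)[C@H]2COCc2ccccc2)cc(OC)c1OS(=O)(=O)c1ccc(C)cc1
F6 | step 9 | (2R,3S,4S,5S)-2-[4-(benzyloxy)-3,5-dimethoxyphenyl]-3,4-bis[(benzyloxy)methyl]-5-(4-hydroxy-3,5-dimethoxyphenyl)tetrahydrofuran | COc1cc([C@H]2O[C@@H](c3cc(OC)c(OCc4ccccc4)c(OC)c3)[C@H](COCc3ccccc3)[C@H]2COCc2ccccc2)cc(OC)c1O
F7 | step 6 | (4S,5S)-4-[(benzyloxy)methyl]-5-[3,5-dimethoxy-4-(tosyloxy)phenyl]-3-[(4,4,5,5-tetramethyl-1,3,2-dioxaborolan-2-yl)methyl]dihydrofuran-2(3H)-one (C3 epimer mixture) | COc1cc([C@H]2OC(=O)C(CB3OC(C)(C)C(C)(C)O3)[C@H]2COCc2ccccc2)cc(OC)c1OS(=O)(=O)c1ccc(C)cc1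
F8 | step 6 | (3S,4S,5S)-4-[(benzyloxy)methyl]-5-[3,5-dimethoxy-4-(tosyloxy)phenyl]-3-(hydroxymethyl)dihydrofuran-2(3H)-one | COc1cc([C@H]2OC(=O)[C@H](CO)[C@H]2COCc2ccccc2)cc(OC)c1OS(=O)(=O)c1ccc(C)cc1
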